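Ring A of the flavone is disconnected at C5–C6, C7–C8 and C8–C8a, so that a benzene ring is grown onto a finished 4-pyranone that already carries ring B, the C3 methoxy group and the C4 carbonyl. The feature exploited is the hydroquinone-type ring A: oxygens at C5 and C8 para to each other, with C6–H and C7–O between them. A Dötz benzannulation of a pyranon-3-yl methoxycarbene chromium complex with ethynylboronic acid pinacol ester sets C5–OMe, C6–H, C7–B (masked hydroxyl) and free C8–OH in one operation. The precursor is the pentacarbonylchromium methoxycarbene at C3 of a 5-methoxy-6-aryl-4-pyranone with C2–H free, its 4'-phenol held as a fluoride-labile SEM ether.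

Key step: step 7

Remark: SEM = 2-(trimethylsilyl)ethoxymethyl. This acetal is chosen for the 4'-oxygen because it tolerates every basic, nucleophilic and organometallic step and leaves with fluoride, so no acid meets the aryl prenyl ether at the end. The target has no stereocenter, and the geometry of enaminone 6 is immaterial.

Step 1
Reactants: 1 methyl 4-hydroxy-3-methoxybenzoate (methyl vanillate)
Product: 2 methyl 3-methoxy-4-{[2-(trimethylsilyl)ethoxy]methoxy}benzoate
Conditions: SEMCl, i-Pr2NEt, CH2Cl2, 0 °C → rt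
Reagents that add atoms: 2-(trimethylsilyl)ethoxymethyl chloride (SEMCl), C[Si](C)(C)CCOCCl
Why: Williamson-type O-alkylation of the phenol by the reactive α-chloro ether should be clean, since the methyl ester is inert to the amine base.

Step 2
Reactants: 2 methyl 3-methoxy-4-{[2-(trimethylsilyl)ethoxy]methoxy}benzoate
Product: 3 3-methoxy-4-{[2-(trimethylsilyl)ethoxy]methoxy}benzoic acid
Conditions: LiOH·H2O, THF/MeOH/H2O, 40 °C; then aq. citric acid to pH 4, 0 °C
Reagents that add atoms: lithium hydroxide, [Li+].[OH-]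
Why: Saponification of the benzoate should proceed normally, because the SEM acetal is stable to hydroxide and to the brief, weakly acidic work-up.

Step 3
Reactants: 4 methyl 4-methoxy-3-oxobutanoate; 5 N,N-dimethylformamide dimethyl acetal
Product: 6 methyl (2Z)-2-[(dimethylamino)methylidene]-4-methoxy-3-oxobutanoate
Conditions: neat, rt → 40 °C; MeOH removed under vacuum
Reagents that add atoms: none
Why: The formamide acetal condenses at the doubly activated C2 methylene of the β-keto ester (enaminone formation), the more acidic of the two enolisable positions.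

Step 4
Reactants: 3 3-methoxy-4-{[2-(trimethylsilyl)ethoxy]methoxy}benzoic acid; 6 methyl (2Z)-2-[(dimethylamino)methylidene]-4-methoxy-3-oxobutanoate
Product: 9 methyl 5-methoxy-6-(3-methoxy-4-{[2-(trimethylsilyl)ethoxy]methoxy}phenyl)-4-oxo-4H-pyran-3-carboxylate, via aroyl chloride 7 (not isolated), via open-chain diketo enaminone 8 (not isolated)
Conditions: (a) 3, 1-chloro-N,N,2-trimethylprop-1-en-1-amine, CH2Cl2, 0 °C → rt; (b) 6 (2.2 equiv), LiN(SiMe3)2 (2.2 equiv), THF, −78 °C, then 7, −78 → −20 °C; (c) AcOH, rt → 40 °C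
Reagents that add atoms: none
Why: The lithium enolate at C4 of 6 is C-acylated by the aroyl chloride (Claisen-type acylation, the second equivalent of enolate taking up the acidic diketone proton), and on acidification the aryl ketone enol displaces dimethylamine from the aminomethylidene carbon by addition–elimination, the standard enaminone route to 4-pyranones; the chloroenamine makes the acid chloride without HCl, so the acetal is not at risk.

Step 5
Reactants: 9 methyl 5-methoxy-6-(3-methoxy-4-{[2-(trimethylsilyl)ethoxy]methoxy}phenyl)-4-oxo-4H-pyran-3-carboxylate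
Product: 10 5-methoxy-6-(3-methoxy-4-{[2-(trimethylsilyl)ethoxy]methoxy}phenyl)-4-oxo-4H-pyran-3-carboxylic acid
Conditions: Me3SnOH, ClCH2CH2Cl, 70 °C; then cold 0.1 M aq. HCl wash
Reagents that add atoms: trimethyltin hydroxide, C[Sn](C)(C)O
Why: Me3SnOH delivers hydroxide to the ester carbonyl through tin coordination under neutral conditions (mild methyl ester hydrolysis), which spares the acetal and avoids the ring opening that free hydroxide would cause by attack at the electrophilic C2 of the pyranone.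

Step 6
Reactants: 10 5-methoxy-6-(3-methoxy-4-{[2-(trimethylsilyl)ethoxy]methoxy}phenyl)-4-oxo-4H-pyran-3-carboxylic acid; 11 chromium hexacarbonyl, Cr(CO)6
Product: 14 pentacarbonyl{methoxy[5-methoxy-6-(3-methoxy-4-{[2-(trimethylsilyl)ethoxy]methoxy}phenyl)-4-oxo-4H-pyran-3-yl]methylidene}chromium, via pyranone acid chloride 12 (not isolated), via sodium acylchromate 13 (not isolated)
Conditions: (a) 10, 1-chloro-N,N,2-trimethylprop-1-en-1-amine (1.0 equiv), CH2Cl2, rt, then evaporation; (b) Cr(CO)6, NaC10H8 (2 equiv), THF, −78 °C (gives Na2Cr(CO)5), then 12 in THF, −78 → 0 °C; (c) Me3OBF4 (1.05 equiv), CH2Cl2, 0 °C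
Reagents that add atoms: trimethyloxonium tetrafluoroborate, C[O+](C)C.F[B-](F)(F)F
Why: The strongly nucleophilic pentacarbonylchromate dianion substitutes the acid chloride at −78 °C to give the acylchromate, whose anionic oxygen is methylated by one equivalent of oxonium salt faster than the neutral pyranone carbonyl (acid chloride route to Fischer carbene complexes, the usual choice when the matching organolithium reagent cannot be made).

Step 7
Reactants: 14 pentacarbonyl{methoxy[5-methoxy-6-(3-methoxy-4-{[2-(trimethylsilyl)ethoxy]methoxy}phenyl)-4-oxo-4H-pyran-3-yl]methylidene}chromium; 15 2-ethynyl-4,4,5,5-tetramethyl-1,3,2-dioxaborolane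
Product: 16 8-hydroxy-3,5-dimethoxy-2-(3-methoxy-4-{[2-(trimethylsilyl)ethoxy]methoxy}phenyl)-7-(4,4,5,5-tetramethyl-1,3,2-dioxaborolan-2-yl)-4H-chromen-4-one
Conditions: 15 (2 equiv), THF, 50 °C, argon; then air, rt
Reagents that add atoms: none
Why: Thermal loss of one CO ligand from 14 opens a coordination site for 15, which inserts into the Cr=C bond to give a vinylcarbene (C5–C6); a CO ligand then inserts to give a chromium-bound vinylketene (C7–C8), which closes onto the pyranone C2–H carbon (C8–C8a) before the cyclohexadienone tautomerises to the phenol. The closest known reaction type is the Dötz benzannulation of aryl and alkenyl Fischer carbene complexes with alkynylboronic esters, which gives ortho-borylated hydroquinone monomethyl ethers. Ring A is the only ring formed, by a thermal 6π-electrocyclization of the dienylketene, a six-membered carbocyclic closure onto the only sp2 C–H position next to the carbene-bearing carbon, so no other closure site exists. No stereocenter is created. The selectivity needed is the regiochemistry of alkyne insertion: a terminal alkyne places its substituted carbon away from the carbene carbon and next to the CO-derived carbon, and the large steric difference between H and the pinacolboryl group should put boron at C7 and hydrogen at C6. The carbene carbon thus becomes C5 with its methoxy group and the carbonyl ligand becomes C8–OH, while chromium in THF favours CO insertion over five-membered ring formation.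

Step 8
Reactants: 16 8-hydroxy-3,5-dimethoxy-2-(3-methoxy-4-{[2-(trimethylsilyl)ethoxy]methoxy}phenyl)-7-(4,4,5,5-tetramethyl-1,3,2-dioxaborolan-2-yl)-4H-chromen-4-one
Product: 17 3,5,8-trimethoxy-2-(3-methoxy-4-{[2-(trimethylsilyl)ethoxy]methoxy}phenyl)-7-(4,4,5,5-tetramethyl-1,3,2-dioxaborolan-2-yl)-4H-chromen-4-one
Conditions: MeI, K2CO3, acetone, 40 °C
Reagents that add atoms: iodomethane, CI
Why: Williamson O-methylation of the only free phenol (C8) should be straightforward, the pinacol boronic ester and the acetal being inert to carbonate in dry acetone.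

Step 9
Reactants: 17 3,5,8-trimethoxy-2-(3-methoxy-4-{[2-(trimethylsilyl)ethoxy]methoxy}phenyl)-7-(4,4,5,5-tetramethyl-1,3,2-dioxaborolan-2-yl)-4H-chromen-4-one
Product: 18 7-hydroxy-3,5,8-trimethoxy-2-(3-methoxy-4-{[2-(trimethylsilyl)ethoxy]methoxy}phenyl)-4H-chromen-4-one
Conditions: 30% aq. H2O2, 1 M aq. NaOH, THF, 0 °C; then aq. NH4Cl
Reagents that add atoms: hydrogen peroxide, OO
Why: Hydroperoxide adds to boron and the aryl group migrates from boron to oxygen (oxidation of an arylboronic ester to a phenol), which fixes the oxygen at C7, and the 3-methoxyflavone core and the acetal tolerate cold alkaline peroxide.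

Step 10
Reactants: 18 7-hydroxy-3,5,8-trimethoxy-2-(3-methoxy-4-{[2-(trimethylsilyl)ethoxy]methoxy}phenyl)-4H-chromen-4-one; 19 1-bromo-3-methylbut-2-ene (prenyl bromide)
Product: 20 3,5,8-trimethoxy-2-(3-methoxy-4-{[2-(trimethylsilyl)ethoxy]methoxy}phenyl)-7-[(3-methylbut-2-en-1-yl)oxy]-4H-chromen-4-one
Conditions: K2CO3, acetone, 50 °C
Reagents that add atoms: none
Why: The C7 phenol, acidic because it is conjugated through ring A with the C4 carbonyl, is the only free hydroxyl and should undergo SN2 O-alkylation by the primary allylic bromide (Williamson ether synthesis).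

Step 11
Reactants: 20 3,5,8-trimethoxy-2-(3-methoxy-4-{[2-(trimethylsilyl)ethoxy]methoxy}phenyl)-7-[(3-methylbut-2-en-1-yl)oxy]-4H-chromen-4-one
Product: 21 2-(4-hydroxy-3-methoxyphenyl)-3,5,8-trimethoxy-7-[(3-methylbut-2-en-1-yl)oxy]-4H-chromen-4-one (4'-hydroxy-3,5,8,3'-tetramethoxy-7-prenyloxyflavone)
Conditions: Bu4NF (1 M in THF, excess), THF, 60 °C; then aq. NH4Cl
Reagents that add atoms: none
Why: Fluoride attacks silicon and the acetal fragments to ethene, formaldehyde and the 4'-phenoxide (fluoride-induced SEM cleavage), a release helped by the leaving ability of a phenoxide conjugated with the chromone and run without acid, so the aryl prenyl ether, the four methyl ethers and the flavone should be untouched.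

Compound list
1 | methyl 4-hydroxy-3-methoxybenzoate (methyl vanillate) | COC(=O)c1ccc(O)c(OC)c1 | starting material
2 | methyl 3-methoxy-4-{[2-(trimethylsilyl)ethoxy]methoxy}benzoate | COC(=O)c1ccc(OCOCC[Si](C)(C)C)c(OC)c1 | intermediate
3 | 3-methoxy-4-{[2-(trimethylsilyl)ethoxy]methoxy}benzoic acid | OC(=O)c1ccc(OCOCC[Si](C)(C)C)c(OC)c1 | intermediate
4 | methyl 4-methoxy-3-oxobutanoate | COCC(=O)CC(=O)OC | starting material
5 | N,N-dimethylformamide dimethyl acetal | COC(OC)N(C)C | starting material
6 | methyl (2Z)-2-[(dimethylamino)methylidene]-4-methoxy-3-oxobutanoate | COCC(=O)/C(C(=O)OC)=C/N(C)C | intermediate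
7 | 3-methoxy-4-{[2-(trimethylsilyl)ethoxy]methoxy}benzoyl chloride | ClC(=O)c1ccc(OCOCC[Si](C)(C)C)c(OC)c1 | intermediate (not isolated)
8 | methyl 2-[(dimethylamino)methylidene]-4-methoxy-5-(3-methoxy-4-{[2-(trimethylsilyl)ethoxy]methoxy}phenyl)-3,5-dioxopentanoate (racemic at C4, enolisable, alkene geometry undefined) | COC(=O)C(=CN(C)C)C(=O)C(OC)C(=O)c1ccc(OCOCC[Si](C)(C)C)c(OC)c1 | intermediate (not isolated)
9 | methyl 5-methoxy-6-(3-methoxy-4-{[2-(trimethylsilyl)ethoxy]methoxy}phenyl)-4-oxo-4H-pyran-3-carboxylate | COC(=O)c1coc(-c2ccc(OCOCC[Si](C)(C)C)c(OC)c2)c(OC)c1=O | intermediate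
10 | 5-methoxy-6-(3-methoxy-4-{[2-(trimethylsilyl)ethoxy]methoxy}phenyl)-4-oxo-4H-pyran-3-carboxylic acid | OC(=O)c1coc(-c2ccc(OCOCC[Si](C)(C)C)c(OC)c2)c(OC)c1=O | intermediate
11 | chromium hexacarbonyl, Cr(CO)6 | O=C=[Cr](=C=O)(=C=O)(=C=O)(=C=O)=C=O | starting material
12 | 5-methoxy-6-(3-methoxy-4-{[2-(trimethylsilyl)ethoxy]methoxy}phenyl)-4-oxo-4H-pyran-3-carbonyl chloride | ClC(=O)c1coc(-c2ccc(OCOCC[Si](C)(C)C)c(OC)c2)c(OC)c1=O | intermediate (not isolated)
13 | sodium pentacarbonyl{[5-methoxy-6-(3-methoxy-4-{[2-(trimethylsilyl)ethoxy]methoxy}phenyl)-4-oxo-4H-pyran-3-yl]carbonyl}chromate | [Na+].[O-]C(=[Cr](=C=O)(=C=O)(=C=O)(=C=O)=C=O)c1coc(-c2ccc(OCOCC[Si](C)(C)C)c(OC)c2)c(OC)c1=O | intermediate (not isolated)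
14 | pentacarbonyl{methoxy[5-methoxy-6-(3-methoxy-4-{[2-(trimethylsilyl)ethoxy]methoxy}phenyl)-4-oxo-4H-pyran-3-yl]methylidene}chromium | COC(=[Cr](=C=O)(=C=O)(=C=O)(=C=O)=C=O)c1coc(-c2ccc(OCOCC[Si](C)(C)C)c(OC)c2)c(OC)c1=O | intermediate (key-step precursor)
15 | 2-ethynyl-4,4,5,5-tetramethyl-1,3,2-dioxaborolane | C#CB1OC(C)(C)C(C)(C)O1 | starting material
16 | 8-hydroxy-3,5-dimethoxy-2-(3-methoxy-4-{[2-(trimethylsilyl)ethoxy]methoxy}phenyl)-7-(4,4,5,5-tetramethyl-1,3,2-dioxaborolan-2-yl)-4H-chromen-4-one | COc1cc(-c2oc3c(O)c(B4OC(C)(C)C(C)(C)O4)cc(OC)c3c(=O)c2OC)ccc1OCOCC[Si](C)(C)C | intermediate (key-step product)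
17 | 3,5,8-trimethoxy-2-(3-methoxy-4-{[2-(trimethylsilyl)ethoxy]methoxy}phenyl)-7-(4,4,5,5-tetramethyl-1,3,2-dioxaborolan-2-yl)-4H-chromen-4-one | COc1cc(-c2oc3c(OC)c(B4OC(C)(C)C(C)(C)O4)cc(OC)c3c(=O)c2OC)ccc1OCOCC[Si](C)(C)C | intermediate
18 | 7-hydroxy-3,5,8-trimethoxy-2-(3-methoxy-4-{[2-(trimethylsilyl)ethoxy]methoxy}phenyl)-4H-chromen-4-one | COc1cc(-c2oc3c(OC)c(O)cc(OC)c3c(=O)c2OC)ccc1OCOCC[Si](C)(C)C | intermediate
19 | 1-bromo-3-methylbut-2-ene (prenyl bromide) | CC(C)=CCBr | starting material
20 | 3,5,8-trimethoxy-2-(3-methoxy-4-{[2-(trimethylsilyl)ethoxy]methoxy}phenyl)-7-[(3-methylbut-2-en-1-yl)oxy]-4H-chromen-4-one | COc1cc(-c2oc3c(OC)c(OCC=C(C)C)cc(OC)c3c(=O)c2OC)ccc1OCOCC[Si](C)(C)C | intermediate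
21 | 2-(4-hydroxy-3-methoxyphenyl)-3,5,8-trimethoxy-7-[(3-methylbut-2-en-1-yl)oxy]-4H-chromen-4-one | COc1cc(-c2oc3c(OC)c(OCC=C(C)C)cc(OC)c3c(=O)c2OC)ccc1O | target

Total step count: 11. Longest linear sequence: 10 steps (steps 1, 2 and 4 to 11 from methyl vanillate; step 3 is a one-step side branch).

Steps most likely to fail

Step 7. Insertion of the boron-substituted alkyne may be slow or lose regiocontrol, and the carbon–boron bond may be lost by protodeboronation beside the newly formed phenol. The fallback sets out from carbene complex 14 and comes back at boronic ester 17, introducing boron only after ring A exists. Complex 14 is heated with ethynyltrimethylsilane (THF, 50 °C; then air), a long-established partner in this benzannulation that places silicon next to the new hydroxyl, which should give 8-hydroxy-3,5-dimethoxy-2-(3-methoxy-4-{[2-(trimethylsilyl)ethoxy]methoxy}phenyl)-7-(trimethylsilyl)-4H-chromen-4-one F1. Ipso-iododesilylation (ICl, NaHCO3, CH2Cl2, −78 °C) should give 8-hydroxy-7-iodo-3,5-dimethoxy-2-(3-methoxy-4-{[2-(trimethylsilyl)ethoxy]methoxy}phenyl)-4H-chromen-4-one F2. O-Methylation (MeI, K2CO3, acetone) then gives 7-iodo-3,5,8-trimethoxy-2-(3-methoxy-4-{[2-(trimethylsilyl)ethoxy]methoxy}phenyl)-4H-chromen-4-one F3, and Miyaura borylation (B2pin2, Pd(dppf)Cl2, KOAc, dioxane, 80 °C) returns to 17.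

Step 6. Electron transfer from the chromate dianion to the electron-poor pyranone, or its conjugate addition at C2, may outrun substitution at the acyl chloride. The fallback sets out from acid 10 and comes back at carbene complex 14 with the polarity reversed (classical Fischer synthesis from a carbon nucleophile and a CO ligand). Ipso-iododecarboxylation of 10 (N-iodosuccinimide, LiOAc cat., MeCN, rt → 50 °C; Hunsdiecker-type halodecarboxylation of a vinylogous β-keto acid) should give 5-iodo-3-methoxy-2-(3-methoxy-4-{[2-(trimethylsilyl)ethoxy]methoxy}phenyl)-4H-pyran-4-one F4. Iodine–magnesium exchange (i-PrMgCl·LiCl, THF, −40 °C) gives chloro[5-methoxy-6-(3-methoxy-4-{[2-(trimethylsilyl)ethoxy]methoxy}phenyl)-4-oxo-4H-pyran-3-yl]magnesium F5. Addition of F5 to Cr(CO)6 (−40 → 0 °C) gives the chloromagnesium pentacarbonyl(pyranonylcarbonyl)chromate F6, and O-methylation with Me3OBF4 (CH2Cl2, 0 °C) returns to 14.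

Step 5. The hydroxide donor may add in conjugate fashion to C2 of the doubly activated pyranone and open the ring, or the vinylogous β-keto acid may lose CO2 on heating. The fallback sets out from keto ester 4 and comes back at acid 10, replacing hydrolysis by hydrogenolysis of a benzyl ester. Transesterification of 4 with benzyl alcohol (toluene, reflux, MeOH distilled off) gives benzyl 4-methoxy-3-oxobutanoate F7, and condensation with 5 gives benzyl 2-[(dimethylamino)methylidene]-4-methoxy-3-oxobutanoate F8. Acylation with aroyl chloride 7 under the conditions of step 4 passes through benzyl 2-[(dimethylamino)methylidene]-4-methoxy-5-(3-methoxy-4-{[2-(trimethylsilyl)ethoxy]methoxy}phenyl)-3,5-dioxopentanoate F9 (not isolated) to benzyl 5-methoxy-6-(3-methoxy-4-{[2-(trimethylsilyl)ethoxy]methoxy}phenyl)-4-oxo-4H-pyran-3-carboxylate F10. Hydrogenolysis (H2, Pd/C, EtOAc, rt) then releases 10 under neutral conditions that leave the aryl SEM ether and the pyranone intact.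

Further compounds
F1 | step 7 | 8-hydroxy-3,5-dimethoxy-2-(3-methoxy-4-{[2-(trimethylsilyl)ethoxy]methoxy}phenyl)-7-(trimethylsilyl)-4H-chromen-4-one | COc1cc(-c2oc3c(O)c([Si](C)(C)C)cc(OC)c3c(=O)c2OC)ccc1OCOCC[Si](C)(C)C
F2 | step 7 | 8-hydroxy-7-iodo-3,5-dimethoxy-2-(3-methoxy-4-{[2-(trimethylsilyl)ethoxy]methoxy}phenyl)-4H-chromen-4-one | COc1cc(-c2oc3c(O)c(I)cc(OC)c3c(=O)c2OC)ccc1OCOCC[Si](C)(C)C
F3 | step 7 | 7-iodo-3,5,8-trimethoxy-2-(3-methoxy-4-{[2-(trimethylsilyl)ethoxy]methoxy}phenyl)-4H-chromen-4-one | COc1cc(-c2oc3c(OC)c(I)cc(OC)c3c(=O)c2OC)ccc1OCOCC[Si](C)(C)C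
F4 | step 6 | 5-iodo-3-methoxy-2-(3-methoxy-4-{[2-(trimethylsilyl)ethoxy]methoxy}phenyl)-4H-pyran-4-one | COc1cc(-c2occ(I)c(=O)c2OC)ccc1OCOCC[Si](C)(C)C
F5 | step 6 | chloro[5-methoxy-6-(3-methoxy-4-{[2-(trimethylsilyl)ethoxy]methoxy}phenyl)-4-oxo-4H-pyran-3-yl]magnesium | COc1cc(-c2occ([Mg]Cl)c(=O)c2OC)ccc1OCOCC[Si](C)(C)C
F6 | step 6 | chloromagnesium pentacarbonyl{[5-methoxy-6-(3-methoxy-4-{[2-(trimethylsilyl)ethoxy]methoxy}phenyl)-4-oxo-4H-pyran-3-yl]carbonyl}chromate | Cl[Mg+].[O-]C(=[Cr](=C=O)(=C=O)(=C=O)(=C=O)=C=O)c1coc(-c2ccc(OCOCC[Si](C)(C)C)c(OC)c2)c(OC)c1=O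
F7 | step 5 | benzyl 4-methoxy-3-oxobutanoate | COCC(=O)CC(=O)OCc1ccccc1
F8 | step 5 | benzyl (2Z)-2-[(dimethylamino)methylidene]-4-methoxy-3-oxobutanoate | COCC(=O)/C(C(=O)OCc1ccccc1)=C/N(C)C
F9 | step 5 | benzyl 2-[(dimethylamino)methylidene]-4-methoxy-5-(3-methoxy-4-{[2-(trimethylsilyl)ethoxy]methoxy}phenyl)-3,5-dioxopentanoate (racemic, enolisable) | O=C(OCc1ccccc1)C(=CN(C)C)C(=O)C(OC)C(=O)c1ccc(OCOCC[Si](C)(C)C)c(OC)c1
F10 | step 5 | benzyl 5-methoxy-6-(3-methoxy-4-{[2-(trimethylsilyl)ethoxy]methoxy}phenyl)-4-oxo-4H-pyran-3-carboxylate | O=C(OCc1ccccc1)c1coc(-c2ccc(OCOCC[Si](C)(C)C)c(OC)c2)c(OC)c1=O
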